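**Retrosynthetic overview**

1. Feature used: ring B is a 1,2,3,5-tetrasubstituted benzene (C3a, C7a–O1, C7–OH, C5–flavanone) fused to the dihydrofuran along C3a–C7a. Its six carbons map onto C3–C6 of a pyridazine plus the two carbons of an alkyne held on furan C3, with O1 as the link.
2. Last disconnection: the bond from flavanone C2 to benzofuran C5, giving an arylboronic acid and 5,7-bis(benzyloxy)chromone (rings A and C bought as the chromone); an enantioselective conjugate addition sets flavanone C2.
3. Key disconnection: C3a–C7a and C4–C5 of ring B, by an intramolecular diazine/alkyne [4+2] cycloaddition with loss of N2, which closes the dihydrofuran ring and ring B in one operation.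
4. Precursor: the ether of an anti homopropargylic alcohol with 4-benzyloxy-3,6-dichloropyridazine; both sp3 centres of the dihydrofuran come from the addition of a chiral allenylzinc to O-benzylvanillin.
5. Ring order: guaiacyl ring, diazine and chromone are bought; dihydrofuran and ring B are formed together; ring C of the flavanone is completed last at C2.

Key step: step 9

Assumption: in the transfer hydrogenation of the ynone of step 3 the catalyst recognises the alkynyl group as it does in alkynyl methyl ketones, so Ru[(S,S)-TsDPEN](p-cymene) should give the (R)-carbinol (same spatial sense as the (S)-alkynyl methyl carbinols; the label changes because CH2OSi outranks the alkyne).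

Assumption: the pyridine-oxazoline palladium catalyst shows on the chromone the facial preference it shows on β-substituted cyclic enones ((S)-ligand giving the (R)-β-aryl ketone), so the (R)-ligand is used for the (2S)-flavanone.

Abbreviations: TBS = tert-butyldimethylsilyl, TMS = trimethylsilyl, Bn = benzyl, Ms = methanesulfonyl.

**Step 1**
Reactants: 1 (TBS-oxy)acetaldehyde; 2 lithium (trimethylsilyl)acetylide (commercial THF solution)
Product: 3 (±)-1-(TBS-oxy)-4-(trimethylsilyl)but-3-yn-2-ol
Conditions: THF, −78 °C; aq NH4Cl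
Reagents that add atoms: none
Why: Nucleophilic 1,2-addition of a lithium acetylide to an aldehyde, the carbinol centre being formed racemic on purpose because it is erased in step 2.

**Step 2**
Reactants: 3 (±)-1-(TBS-oxy)-4-(trimethylsilyl)but-3-yn-2-ol
Product: 4 1-(TBS-oxy)-4-(trimethylsilyl)but-3-yn-2-one
Conditions: Dess–Martin periodinane, CH2Cl2, 0 °C → rt
Reagents that add atoms: none
Why: Dess–Martin oxidation of a propargylic alcohol to the ynone under near-neutral conditions that leave both silyl groups in place.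

**Step 3**
Reactants: 4 1-(TBS-oxy)-4-(trimethylsilyl)but-3-yn-2-one
Product: 5 (R)-1-(TBS-oxy)-4-(trimethylsilyl)but-3-yn-2-ol
Conditions: Ru[(S,S)-TsDPEN](p-cymene) (2 mol%), i-PrOH, rt
Reagents that add atoms: none
Why: Noyori asymmetric transfer hydrogenation of an alkynyl ketone, in which the alkynyl group takes the place next to the arene ligand in the six-membered hydride-transfer transition state so that the (S,S)-catalyst sets the carbinol centre as (R).

**Step 4**
Reactants: 5 (R)-1-(TBS-oxy)-4-(trimethylsilyl)but-3-yn-2-ol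
Product: 6 (R)-1-(TBS-oxy)-4-(trimethylsilyl)but-3-yn-2-yl methanesulfonate
Conditions: MsCl, Et3N, CH2Cl2, −78 → 0 °C
Reagents that add atoms: methanesulfonyl chloride, CS(=O)(=O)Cl
Why: Sulfonylation at oxygen (O–S bond formation), which cannot touch the carbinol configuration.

**Step 5**
Reactants: 6 (R)-1-(TBS-oxy)-4-(trimethylsilyl)but-3-yn-2-yl methanesulfonate; 7 4-benzyloxy-3-methoxybenzaldehyde
Product: 9 (1R,2S)-1-(4-benzyloxy-3-methoxyphenyl)-2-[(TBS-oxy)methyl]-4-(trimethylsilyl)but-3-yn-1-ol (anti), via allenylzinc reagent 8 (not isolated)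
Conditions: Pd(OAc)2 (5 mol%), PPh3 (5 mol%), Et2Zn (3 equiv), THF, −78 → −20 °C; aq NH4Cl
Reagents that add atoms: none
Why: SE2′ propargylation of an aldehyde by a chiral allenylzinc: zerovalent palladium formed in the flask displaces the mesylate in an anti SN2′ sense, Et2Zn transmetallates the allenylpalladium with retention to 8, and 8 adds through a cyclic transition state, so that the propargylic centre is set as (S) by net inversion of the mesylate centre and the carbinol centre as (R) by the anti preference (aryl group away from the allene substituent) of that transition state.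

**Step 6**
Reactants: 9 (1R,2S)-1-(4-benzyloxy-3-methoxyphenyl)-2-[(TBS-oxy)methyl]-4-(trimethylsilyl)but-3-yn-1-ol
Product: 10 (1R,2S)-1-(4-benzyloxy-3-methoxyphenyl)-2-[(TBS-oxy)methyl]but-3-yn-1-ol
Conditions: K2CO3, MeOH, 0 °C → rt
Reagents that add atoms: none
Why: Methoxide-induced protiodesilylation of the alkynylsilane, selective because the C(sp)–Si bond is far more labile to base than the O–Si bond of the TBS ether.

**Step 7**
Reactants: 11 3,4,6-trichloropyridazine
Product: 12 4-(benzyloxy)-3,6-dichloropyridazine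
Conditions: BnOH (1.0 equiv), NaH (1.05 equiv), THF, 0 °C → rt
Reagents that add atoms: benzyl alcohol, OCc1ccccc1
Why: Nucleophilic aromatic substitution (addition–elimination), which takes place at C4 because this carbon is para-type to N1 and flanked by chlorine-bearing carbons, as known for alkoxides with 3,4,6-trichloropyridazine.

**Step 8**
Reactants: 10 (1R,2S)-1-(4-benzyloxy-3-methoxyphenyl)-2-[(TBS-oxy)methyl]but-3-yn-1-ol; 12 4-(benzyloxy)-3,6-dichloropyridazine
Product: 14 4-(benzyloxy)-3-{[(1R,2S)-1-(4-benzyloxy-3-methoxyphenyl)-2-[(TBS-oxy)methyl]but-3-yn-1-yl]oxy}-6-chloropyridazine, via sodium alkoxide 13 (not isolated)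
Conditions: NaH (1.05 equiv), THF, 0 °C; then 12 (1.1 equiv), 0 °C → rt
Reagents that add atoms: none
Why: Nucleophilic aromatic substitution by the secondary alkoxide at C3, the carbon next to the benzyloxy group, because that donor is conjugated through C5=C6 with N1 and so deactivates C6, by analogy with the 3-selective substitution of 4-donor-substituted 3,6-dichloropyridazines, while only the O–H bond of 10 reacts so that both stereocentres are kept.

**Step 9**
Reactants: 14 4-(benzyloxy)-3-{[(1R,2S)-1-(4-benzyloxy-3-methoxyphenyl)-2-[(TBS-oxy)methyl]but-3-yn-1-yl]oxy}-6-chloropyridazine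
Product: 16 trans-(2R,3S)-7-(benzyloxy)-2-(4-benzyloxy-3-methoxyphenyl)-3-[(TBS-oxy)methyl]-5-chloro-2,3-dihydrobenzofuran, via diazabicyclooctatriene adduct 15 (not isolated)
Conditions: N,N-diethylaniline (0.02 M), 200 °C, sealed tube, Ar
Reagents that add atoms: none
Why: The 1,2-diazine acts as the electron-poor 4π component (C3 to C6) and the tethered terminal alkyne as the 2π component in a thermal intramolecular inverse-electron-demand Diels–Alder reaction, giving the 2,3-diazabicyclo[2.2.2]octatriene 15, which loses N2 by retro-[4+2] so that ring B emerges aromatic without an oxidant. The closest known reaction is the thermal cyclisation of 3-chloro-6-(but-3-ynyloxy)pyridazines to 5-chloro-2,3-dihydrobenzofurans. The dihydrofuran ring closes in the fused mode through the three-atom O1–C2–C3 tether (bond C3a–C7a, five-membered ring), and ring B is completed by the second bond C4–C5 and the departure of N2. No lasting stereocentre is formed (the bridgehead centres of 15 vanish with N2), and C2 and C3 lie outside the reacting π systems and carry no hydrogen that is acidic under neutral thermolysis, so the trans relationship from step 5 is kept. The selectivity needed is regiochemical (benzyloxy to C7, chlorine to C5) and the tether enforces it, since the internal alkyne carbon can reach only C3 of the diazine; the 6-chloro group lowers the diene LUMO against the two alkoxy donors, the two tether substituents favour the folded rotamer, and the amine solvent takes up traces of HCl that could ionise the benzylic C–O bond.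

**Step 10**
Reactants: 16 trans-(2R,3S)-7-(benzyloxy)-2-(4-benzyloxy-3-methoxyphenyl)-3-[(TBS-oxy)methyl]-5-chloro-2,3-dihydrobenzofuran
Product: 17 [(2R,3S)-7-(benzyloxy)-2-(4-benzyloxy-3-methoxyphenyl)-3-[(TBS-oxy)methyl]-2,3-dihydrobenzofuran-5-yl]boronic acid
Conditions: B2(OH)4 (3 equiv), KOAc (3 equiv), PdCl(2′-aminobiphenyl-2-yl)(XPhos) (second-generation XPhos palladacycle, 2 mol%), XPhos (4 mol%), EtOH, 80 °C
Reagents that add atoms: tetrahydroxydiboron, OB(O)B(O)O
Why: Miyaura-type borylation of an aryl chloride, in which the bulky electron-rich XPhos ligand allows oxidative addition of the electron-rich C–Cl bond to zerovalent palladium and acetate-assisted transmetallation with tetrahydroxydiboron gives the boronic acid directly.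

**Step 11**
Reactants: 18 5,7-dihydroxy-4H-chromen-4-one
Product: 19 5,7-bis(benzyloxy)-4H-chromen-4-one
Conditions: BnBr (2.5 equiv), K2CO3 (3 equiv), DMF, 70 °C
Reagents that add atoms: benzyl bromide, BrCc1ccccc1
Why: Williamson ether synthesis on both phenols, the hydrogen-bonded 5-OH needing the raised temperature.

**Step 12**
Reactants: 17 [(2R,3S)-7-(benzyloxy)-2-(4-benzyloxy-3-methoxyphenyl)-3-[(TBS-oxy)methyl]-2,3-dihydrobenzofuran-5-yl]boronic acid; 19 5,7-bis(benzyloxy)-4H-chromen-4-one
Product: 20 (2S)-5,7-bis(benzyloxy)-2-[(2R,3S)-7-(benzyloxy)-2-(4-benzyloxy-3-methoxyphenyl)-3-[(TBS-oxy)methyl]-2,3-dihydrobenzofuran-5-yl]chroman-4-one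
Conditions: Pd(OCOCF3)2 (10 mol%), (R)-4-tert-butyl-2-(pyridin-2-yl)-4,5-dihydrooxazole (12 mol%), NH4PF6 (30 mol%), H2O (5 equiv), ClCH2CH2Cl, 60 °C
Reagents that add atoms: none
Why: Palladium-catalysed asymmetric conjugate addition of an arylboronic acid to a chromone (transmetallation to a cationic aryl complex of divalent palladium, enantio-determining insertion of C2=C3, protonolysis of the palladium enolate by water), in which the tert-butyl group of the (R)-pyridine-oxazoline steers the aryl group to the face of C2 that gives the (2S) centre under catalyst control, the distant dihydrobenzofuran centres having no influence.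

**Step 13**
Reactants: 20 the silyl ether of step 12
Product: 21 (2S)-5,7-bis(benzyloxy)-2-[(2R,3S)-7-(benzyloxy)-2-(4-benzyloxy-3-methoxyphenyl)-3-(hydroxymethyl)-2,3-dihydrobenzofuran-5-yl]chroman-4-one
Conditions: HF·pyridine, pyridine/THF, 0 °C → rt
Reagents that add atoms: none
Why: Fluoride-mediated cleavage of the primary silyl ether under buffered non-basic conditions, which avoid the base-induced retro-oxa-Michael opening and C2 epimerisation of the flavanone.

**Step 14**
Reactants: 21 the tetrabenzyl ether of step 13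
Product: 22 silyhermin B, (2S)-5,7-dihydroxy-2-[(2R,3S)-7-hydroxy-2-(4-hydroxy-3-methoxyphenyl)-3-(hydroxymethyl)-2,3-dihydrobenzofuran-5-yl]chroman-4-one
Conditions: H2 (1 atm), Pd/C (10 wt%), EtOAc/MeOH, rt
Reagents that add atoms: none
Why: Catalytic hydrogenolysis of the four aryl benzyl ethers, which should be cleaved faster than the cyclic benzylic C–O bonds of the flavanone and the dihydrobenzofuran as in the usual debenzylation of such compounds, the reaction being stopped once the uptake for four benzyl groups is reached.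

**Compound list**

1 | (tert-butyldimethylsilyloxy)acetaldehyde | CC(C)(C)[Si](C)(C)OCC=O | starting material
2 | lithium (trimethylsilyl)acetylide | [Li]C#C[Si](C)(C)C | starting material
3 | (±)-1-(tert-butyldimethylsilyloxy)-4-(trimethylsilyl)but-3-yn-2-ol | CC(C)(C)[Si](C)(C)OCC(O)C#C[Si](C)(C)C | intermediate
4 | 1-(tert-butyldimethylsilyloxy)-4-(trimethylsilyl)but-3-yn-2-one | CC(C)(C)[Si](C)(C)OCC(=O)C#C[Si](C)(C)C | intermediate
5 | (R)-1-(tert-butyldimethylsilyloxy)-4-(trimethylsilyl)but-3-yn-2-ol | CC(C)(C)[Si](C)(C)OC[C@H](O)C#C[Si](C)(C)C | intermediate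
6 | (R)-1-(tert-butyldimethylsilyloxy)-4-(trimethylsilyl)but-3-yn-2-yl methanesulfonate | CC(C)(C)[Si](C)(C)OC[C@H](OS(C)(=O)=O)C#C[Si](C)(C)C | intermediate
7 | 4-benzyloxy-3-methoxybenzaldehyde (O-benzylvanillin) | COc1cc(C=O)ccc1OCc1ccccc1 | starting material
8 | (aR)-[4-(tert-butyldimethylsilyloxy)-1-(trimethylsilyl)buta-1,2-dien-1-yl](ethyl)zinc, not isolated | CC[Zn]C([Si](C)(C)C)=[C@]=C([H])CO[Si](C)(C)C(C)(C)C | intermediate
9 | (1R,2S)-1-(4-benzyloxy-3-methoxyphenyl)-2-[(tert-butyldimethylsilyloxy)methyl]-4-(trimethylsilyl)but-3-yn-1-ol | COc1cc([C@H](O)[C@H](CO[Si](C)(C)C(C)(C)C)C#C[Si](C)(C)C)ccc1OCc1ccccc1 | intermediate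
10 | (1R,2S)-1-(4-benzyloxy-3-methoxyphenyl)-2-[(tert-butyldimethylsilyloxy)methyl]but-3-yn-1-ol | COc1cc([C@H](O)[C@H](CO[Si](C)(C)C(C)(C)C)C#C)ccc1OCc1ccccc1 | intermediate
11 | 3,4,6-trichloropyridazine | Clc1cc(Cl)c(Cl)nn1 | starting material
12 | 4-(benzyloxy)-3,6-dichloropyridazine | Clc1cc(OCc2ccccc2)c(Cl)nn1 | intermediate
13 | sodium (1R,2S)-1-(4-benzyloxy-3-methoxyphenyl)-2-[(tert-butyldimethylsilyloxy)methyl]but-3-yn-1-olate, not isolated | COc1cc([C@H]([O-])[C@H](CO[Si](C)(C)C(C)(C)C)C#C)ccc1OCc1ccccc1.[Na+] | intermediate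
14 | 4-(benzyloxy)-3-{[(1R,2S)-1-(4-benzyloxy-3-methoxyphenyl)-2-[(tert-butyldimethylsilyloxy)methyl]but-3-yn-1-yl]oxy}-6-chloropyridazine | COc1cc([C@H](Oc2nnc(Cl)cc2OCc2ccccc2)[C@H](CO[Si](C)(C)C(C)(C)C)C#C)ccc1OCc1ccccc1 | intermediate
15 | furan-fused 2,3-diazabicyclo[2.2.2]octa-2,5,7-triene cycloadduct of 14 (either bridgehead configuration), not isolated | COc1cc([C@@H]2OC34N=NC(Cl)(C=C3OCc5ccccc5)C=C4[C@H]2CO[Si](C)(C)C(C)(C)C)ccc1OCc1ccccc1 | intermediate
16 | trans-(2R,3S)-7-(benzyloxy)-2-(4-benzyloxy-3-methoxyphenyl)-3-[(tert-butyldimethylsilyloxy)methyl]-5-chloro-2,3-dihydrobenzofuran | COc1cc([C@@H]2Oc3c(OCc4ccccc4)cc(Cl)cc3[C@H]2CO[Si](C)(C)C(C)(C)C)ccc1OCc1ccccc1 | intermediate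
17 | [(2R,3S)-7-(benzyloxy)-2-(4-benzyloxy-3-methoxyphenyl)-3-[(tert-butyldimethylsilyloxy)methyl]-2,3-dihydrobenzofuran-5-yl]boronic acid | COc1cc([C@@H]2Oc3c(OCc4ccccc4)cc(B(O)O)cc3[C@H]2CO[Si](C)(C)C(C)(C)C)ccc1OCc1ccccc1 | intermediate
18 | 5,7-dihydroxy-4H-chromen-4-one | O=c1ccoc2cc(O)cc(O)c12 | starting material
19 | 5,7-bis(benzyloxy)-4H-chromen-4-one | O=c1ccoc2cc(OCc3ccccc3)cc(OCc3ccccc3)c12 | intermediate
20 | (2S)-5,7-bis(benzyloxy)-2-[(2R,3S)-7-(benzyloxy)-2-(4-benzyloxy-3-methoxyphenyl)-3-[(tert-butyldimethylsilyloxy)methyl]-2,3-dihydrobenzofuran-5-yl]chroman-4-one | COc1cc([C@@H]2Oc3c(OCc4ccccc4)cc([C@@H]4CC(=O)c5c(OCc6ccccc6)cc(OCc6ccccc6)cc5O4)cc3[C@H]2CO[Si](C)(C)C(C)(C)C)ccc1OCc1ccccc1 | intermediate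
21 | (2S)-5,7-bis(benzyloxy)-2-[(2R,3S)-7-(benzyloxy)-2-(4-benzyloxy-3-methoxyphenyl)-3-(hydroxymethyl)-2,3-dihydrobenzofuran-5-yl]chroman-4-one | COc1cc([C@@H]2Oc3c(OCc4ccccc4)cc([C@@H]4CC(=O)c5c(OCc6ccccc6)cc(OCc6ccccc6)cc5O4)cc3[C@H]2CO)ccc1OCc1ccccc1 | intermediate
22 | silyhermin B | COc1cc([C@@H]2Oc3c(O)cc([C@@H]4CC(=O)c5c(O)cc(O)cc5O4)cc3[C@H]2CO)ccc1O | target

**Step count and risks**

Total step count: 14. Longest linear sequence: 12 steps (steps 1–6, 8, 9, 10, 12, 13, 14).

Steps most likely to fail:

1. Step 9. The diazine carries two alkoxy donors and may be too electron-rich a diene, so that the cycloaddition becomes slower than thermal degradation (ionisation of the benzylic C–O bond to a pyridazinone, or migration of the O-benzyl group to nitrogen). Fallback, setting out from 10 and coming back at 16: the C7 oxygen would be carried through the cycloaddition as an acetyl acceptor and unmasked afterwards.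
   - 3,6-Dichloropyridazine would be acetylated at C4 by a Minisci radical acylation (CH3CHO, t-BuOOH, FeSO4, H2SO4) to 1-(3,6-dichloropyridazin-4-yl)ethan-1-one F1.
   - The sodium alkoxide 13 of 10 would displace the chloride at C3, now activated ortho to the acyl group, to give the 4-acetyl-6-chloropyridazin-3-yl ether F2.
   - The acetyl group lowers the LUMO of the diazine, so F2 should cyclise with loss of N2 at a lower temperature to the 7-acetyl-5-chloro-2,3-dihydrobenzofuran F3.
   - Baeyer–Villiger oxidation (mCPBA, NaHCO3, CH2Cl2), in which the ortho-alkoxyaryl group migrates, would give the aryl acetate F4.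
   - Methanolysis (K2CO3, MeOH) would give the phenol F5, and benzylation (BnBr, K2CO3, DMF) would give 16.

2. Step 12. Insertion of the electron-rich 5,7-dialkoxychromone into the aryl–palladium bond may be slow, so that protodeboronation of the electron-rich boronic acid takes over, or facial control may be eroded. Fallback, setting out from 17 and 19 and coming back at 20: the aryl group would be transferred in a different catalytic manifold, the Hayashi–Miyaura 1,4-addition with monovalent rhodium.
   - Catalyst and conditions: [Rh(OH)(cod)]2 with an electron-poor chiral bisphosphine of the MeO-F12-BIPHEP type, toluene/H2O, rt to 40 °C.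
   - A neutral aryl–rhodium species inserts the chromone and the oxa-π-allyl intermediate is hydrolysed by water.
   - The ligand enantiomer would be fixed beforehand with phenylboronic acid and 19. No new compound is made.

3. Step 5. The propargyl form of the allenylzinc has a β-silyloxy group and may eliminate, and facial discrimination in the cyclic transition state is weaker for aromatic aldehydes, so that the syn diastereomer may form alongside. Fallback, setting out from 7 and coming back at 10: both centres would be set by an auxiliary-controlled anti-aldol reaction, which is at its best with aromatic aldehydes, and the alkyne made afterwards from the acyl carbon.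
   - (R)-4-Benzyloxazolidin-2-one would be acylated with 3-(tert-butyldimethylsilyloxy)propanoic acid (PivCl, Et3N; lithiated auxiliary) to the imide F6.
   - The MgCl2-catalysed Evans anti-aldol reaction with 7 (MgCl2, Et3N, Me3SiCl, EtOAc) would give the silylated anti adduct F7, set free on work-up with CF3CO2H/MeOH as the alcohol F8.
   - Protection (Et3SiOTf, 2,6-lutidine) would give the triethylsilyl ether F9, and reductive removal of the auxiliary (LiBH4, THF/MeOH) the primary alcohol F10.
   - Dess–Martin oxidation would give the aldehyde F11, and Ohira–Bestmann homologation (dimethyl (1-diazo-2-oxopropyl)phosphonate, K2CO3, MeOH) the alkyne F12.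
   - Selective removal of the triethylsilyl group (pyridinium p-toluenesulfonate, MeOH) would give 10.

**Further compounds**

F1 | step 9 | 1-(3,6-dichloropyridazin-4-yl)ethan-1-one | CC(=O)c1cc(Cl)nnc1Cl
F2 | step 9 | 1-[6-chloro-3-{[(1R,2S)-1-(4-benzyloxy-3-methoxyphenyl)-2-[(tert-butyldimethylsilyloxy)methyl]but-3-yn-1-yl]oxy}pyridazin-4-yl]ethan-1-one | COc1cc([C@H](Oc2nnc(Cl)cc2C(C)=O)[C@H](CO[Si](C)(C)C(C)(C)C)C#C)ccc1OCc1ccccc1
F3 | step 9 | 1-[(2R,3S)-2-(4-benzyloxy-3-methoxyphenyl)-3-[(tert-butyldimethylsilyloxy)methyl]-5-chloro-2,3-dihydrobenzofuran-7-yl]ethan-1-one | COc1cc([C@@H]2Oc3c(C(C)=O)cc(Cl)cc3[C@H]2CO[Si](C)(C)C(C)(C)C)ccc1OCc1ccccc1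
F4 | step 9 | (2R,3S)-2-(4-benzyloxy-3-methoxyphenyl)-3-[(tert-butyldimethylsilyloxy)methyl]-5-chloro-2,3-dihydrobenzofuran-7-yl acetate | COc1cc([C@@H]2Oc3c(OC(C)=O)cc(Cl)cc3[C@H]2CO[Si](C)(C)C(C)(C)C)ccc1OCc1ccccc1
F5 | step 9 | (2R,3S)-2-(4-benzyloxy-3-methoxyphenyl)-3-[(tert-butyldimethylsilyloxy)methyl]-5-chloro-2,3-dihydrobenzofuran-7-ol | COc1cc([C@@H]2Oc3c(O)cc(Cl)cc3[C@H]2CO[Si](C)(C)C(C)(C)C)ccc1OCc1ccccc1
F0 | step 12 | none | none
F6 | step 5 | (R)-4-benzyl-3-[3-(tert-butyldimethylsilyloxy)propanoyl]oxazolidin-2-one | CC(C)(C)[Si](C)(C)OCCC(=O)N1[C@H](Cc2ccccc2)COC1=O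
F7 | step 5 | (R)-4-benzyl-3-[(2S,3R)-3-(4-benzyloxy-3-methoxyphenyl)-2-[(tert-butyldimethylsilyloxy)methyl]-3-(trimethylsilyloxy)propanoyl]oxazolidin-2-one | COc1cc([C@H](O[Si](C)(C)C)[C@H](CO[Si](C)(C)C(C)(C)C)C(=O)N2[C@H](Cc3ccccc3)COC2=O)ccc1OCc1ccccc1
F8 | step 5 | (R)-4-benzyl-3-[(2S,3R)-3-(4-benzyloxy-3-methoxyphenyl)-2-[(tert-butyldimethylsilyloxy)methyl]-3-hydroxypropanoyl]oxazolidin-2-one | COc1cc([C@H](O)[C@H](CO[Si](C)(C)C(C)(C)C)C(=O)N2[C@H](Cc3ccccc3)COC2=O)ccc1OCc1ccccc1
F9 | step 5 | (R)-4-benzyl-3-[(2S,3R)-3-(4-benzyloxy-3-methoxyphenyl)-2-[(tert-butyldimethylsilyloxy)methyl]-3-(triethylsilyloxy)propanoyl]oxazolidin-2-one | COc1cc([C@H](O[Si](CC)(CC)CC)[C@H](CO[Si](C)(C)C(C)(C)C)C(=O)N2[C@H](Cc3ccccc3)COC2=O)ccc1OCc1ccccc1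
F10 | step 5 | (2S,3R)-3-(4-benzyloxy-3-methoxyphenyl)-2-[(tert-butyldimethylsilyloxy)methyl]-3-(triethylsilyloxy)propan-1-ol | COc1cc([C@H](O[Si](CC)(CC)CC)[C@H](CO[Si](C)(C)C(C)(C)C)CO)ccc1OCc1ccccc1
F11 | step 5 | (2S,3R)-3-(4-benzyloxy-3-methoxyphenyl)-2-[(tert-butyldimethylsilyloxy)methyl]-3-(triethylsilyloxy)propanal | COc1cc([C@H](O[Si](CC)(CC)CC)[C@H](CO[Si](C)(C)C(C)(C)C)C=O)ccc1OCc1ccccc1
F12 | step 5 | triethylsilyl ether of 10, (1R,2S)-configured | COc1cc([C@H](O[Si](CC)(CC)CC)[C@H](CO[Si](C)(C)C(C)(C)C)C#C)ccc1OCc1ccccc1
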